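**Plan**
1. Retrosynthetic cuts, in order: the C17–C20 bond of the 11-membered ring (radical + enone); the C16 carbonyl and the ester; C7=C8 of ring A (metathesis); C11–C6 and the lactone C–O bond (allylboration/lactonisation); C11–C10 (acylation by an anhydride); C14–C15 and C18–C19 of ring C (Diels–Alder).
2. Forward: ring C → C10 side chain → C6 chain and γ-lactone → ring A → 11-membered ring → 1,2-dione and free acid.
3. Enabling feature: C20, the CH(CH3) carbon of the 11-membered ring, is bonded to C17, the ring-C CH next to the 1,2-dione. C20 is the Markovnikov radical of a terminal alkene and C17 the β-carbon of a C15 enone in ring C.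
4. Stereochemistry: C2 from (R)-citronellal; C9 from the (S)-Roche ester; C14/C19 from the endo Diels–Alder adduct; C11 and C6 from a Felkin-selective (Z)-allylboration; C17 (tether) and C20 (macrocyclic transition state) in the key step.
5. Atom labels: ring A C6–C7=C8(CO2H)–C9(CH3)–C10–C11(spiro); lactone C11–O12–C13(=O)–C14(CH3)–C19; ring C C14–C15(=O)–C16(=O)–C17–C18–C19; bridge C17–C20(CH3)–C21–C2(CH3)–C3–C4–C5–C6.
6. The ring-A carboxyl is carried from the start as a tert-butyl ester: the electron-poor ring-A alkene is a poor hydrogen-atom acceptor and resists SeO2, and the end game shrinks to two steps.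

Key step: step 20

Remark (assumption): the Diels–Alder adduct 19 forms as a racemate; it is resolved in step 14 through the diastereomeric keto acids made with the enantiopure zinc reagent, and the SMILES of 19 shows the enantiomer that is carried on.

**Step 1**
Reactants: 1 (R)-citronellal
Product: 2 (4R)-4,8-dimethylnona-1,7-diene
Conditions: Ph3PCH3Br, KOt-Bu, THF, 0 °C → rt
Reagents that add atoms: methyltriphenylphosphonium bromide, C[P+](c1ccccc1)(c1ccccc1)c1ccccc1.[Br-]
Why: Wittig methylenation of the aldehyde; the stereocentre is β to the carbonyl and cannot epimerise.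

**Step 2**
Reactants: 2 (4R)-4,8-dimethylnona-1,7-diene
Product: 4 (4R)-4-methylhept-6-enal, via epoxide 3 (not isolated)
Conditions: m-CPBA, CH2Cl2, 0 °C; crude epoxide, H5IO6, THF/H2O, 0 °C → rt
Reagents that add atoms: m-chloroperbenzoic acid, O=C(OO)c1cccc(Cl)c1
Why: Prilezhaev epoxidation is selective for the electron-rich trisubstituted alkene over the terminal one, and periodic acid cleaves the epoxide to the aldehyde with loss of acetone.

**Step 3**
Reactants: 4 (4R)-4-methylhept-6-enal
Product: 5 (2E,6R)-6-methylnona-2,8-dienal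
Conditions: Ph3P=CHCHO, toluene, 80 °C
Reagents that add atoms: (triphenylphosphoranylidene)acetaldehyde, O=CC=P(c1ccccc1)(c1ccccc1)c1ccccc1
Why: Wittig reaction with the stabilised formylmethylene ylide should give the (E)-enal.

**Step 4**
Reactants: 5 (2E,6R)-6-methylnona-2,8-dienal
Product: 6 (3E,7R)-7-methyldeca-1,3,9-triene
Conditions: Ph3PCH3Br, KOt-Bu, THF, 0 °C
Reagents that add atoms: methyltriphenylphosphonium bromide, C[P+](c1ccccc1)(c1ccccc1)c1ccccc1.[Br-]
Why: Wittig methylenation (1,2-addition to the enal) gives the terminal (E)-1,3-diene.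

**Step 5**
Reactants: 6 (3E,7R)-7-methyldeca-1,3,9-triene
Product: 7 (Z)-allylboronate [2-((2Z,7R)-7-methyldeca-2,9-dien-1-yl) pinacol boronate]
Conditions: HBpin, Ni(cod)2 (cat.), PCy3 (cat.), toluene, rt
Reagents that add atoms: pinacolborane, CC1(C)OBOC1(C)C
Why: Nickel-catalysed 1,4-hydroboration of the s-cis 1,3-diene puts H on the substituted terminus and boron on the CH2 terminus through a π-allyl nickel species, giving the (Z)-allylboronate; the isolated terminal alkene is not hydroborated by HBpin under these conditions.

**Step 6**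
Reactants: 8 methyl (S)-3-hydroxy-2-methylpropanoate (Roche ester)
Product: 9 methyl (S)-3-(tert-butyldimethylsilyloxy)-2-methylpropanoate
Conditions: TBSCl, imidazole, DMF, rt
Reagents that add atoms: tert-butyldimethylsilyl chloride, CC(C)(C)[Si](C)(C)Cl
Why: Standard silylation of the primary alcohol.

**Step 7**
Reactants: 9 silyl ether ester
Product: 11 (S)-4-(tert-butyldimethylsilyloxy)-3-methylbutan-2-one, via Weinreb amide 10 (not isolated)
Conditions: MeNH(OMe)·HCl, i-PrMgCl, THF, −20 °C; then MeMgBr, 0 °C
Reagents that add atoms: methylmagnesium bromide, C[Mg]Br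
Why: Magnesium-amide aminolysis gives the Weinreb amide and Grignard addition stops at the ketone through the chelated tetrahedral intermediate; low temperature keeps the α-stereocentre.

**Step 8**
Reactants: 11 methyl ketone
Product: 12 (S)-4-(tert-butyldimethylsilyloxy)-3-methylbut-1-en-2-yl triflate
Conditions: KHMDS, PhNTf2, THF, −78 → 0 °C
Reagents that add atoms: N-phenyl-bis(trifluoromethanesulfonimide), O=S(=O)(N(c1ccccc1)S(=O)(=O)C(F)(F)F)C(F)(F)F
Why: Kinetic deprotonation at the methyl group and O-triflation of the less substituted enolate give the terminal enol triflate without enolising the stereocentre.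

**Step 9**
Reactants: 12 enol triflate
Product: 13 tert-butyl (R)-4-(tert-butyldimethylsilyloxy)-3-methyl-2-methylidenebutanoate
Conditions: Pd(OAc)2 (cat.), dppf (cat.), CO (1 atm), t-BuOH, Et3N, DMF, 70 °C
Reagents that add atoms: carbon monoxide, [C-]#[O+]; tert-butanol, CC(C)(C)O
Why: Palladium-catalysed alkoxycarbonylation of an enol triflate (oxidative addition, CO insertion, alcoholysis) gives the 2-substituted acrylate; the stereocentre is now allylic and not acidic.

**Step 10**
Reactants: 13 silyl ether acrylate
Product: 14 tert-butyl (R)-4-hydroxy-3-methyl-2-methylidenebutanoate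
Conditions: HF·pyridine, pyridine, THF, 0 °C → rt
Reagents that add atoms: none
Why: Fluoride cleavage of the primary silyl ether; the tert-butyl ester resists closure to the α-methylene butyrolactone.

**Step 11**
Reactants: 14 hydroxy acrylate
Product: 15 tert-butyl (R)-4-iodo-3-methyl-2-methylidenebutanoate
Conditions: I2, PPh3, imidazole, CH2Cl2, 0 °C
Reagents that add atoms: iodine, II
Why: Appel-type iodination of the primary alcohol; the stereocentre is not involved.

**Step 12**
Reactants: 16 (E)-crotonaldehyde
Product: 17 (E)-1-(tert-butyldimethylsilyloxy)buta-1,3-diene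
Conditions: TBSOTf, Et3N, Et2O, 0 °C → rt
Reagents that add atoms: tert-butyldimethylsilyl triflate, CC(C)(C)[Si](C)(C)OS(=O)(=O)C(F)(F)F
Why: Soft enolisation (O-silylation of the enal, γ-deprotonation) gives the (E)-silyl dienol ether.

**Step 13**
Reactants: 17 silyloxy diene; 18 citraconic anhydride
Product: 19 all-cis bicyclic anhydride (racemate)
Conditions: toluene, 60 °C
Reagents that add atoms: none
Why: Thermal Diels–Alder reaction; the nucleophilic diene terminus bonds to the unsubstituted, more electrophilic alkene carbon, so the silyloxy carbon (C15) ends next to the methyl-bearing quaternary carbon (C14), and endo addition sets C14/C19 cis with OTBS on the same face.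

**Step 14**
Reactants: 15 iodide; 19 bicyclic anhydride (racemate)
Product: 21 keto acid, via alkylzinc iodide 20 (not isolated)
Conditions: 15, Zn dust (activated), DMA/THF, 40 °C; then 19, Ni(acac)2 (cat.), 2,2′-bipyridine, 4-fluorostyrene, THF, 0 °C → rt; aq. HCl; chromatographic separation of the two diastereomers
Reagents that add atoms: none
Why: Nickel-catalysed Negishi-type acylation of the alkylzinc halide by the cyclic anhydride: nickel inserts into the less hindered acyl–oxygen bond (the carbonyl on the CH carbon C19, away from the quaternary C14 and the OTBS group), and because 15 is a single enantiomer the two enantiomers of 19 give separable diastereomers, so this step is also the resolution.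

**Step 15**
Reactants: 21 keto acid
Product: 22 keto methyl ester
Conditions: TMSCHN2, toluene/MeOH, 0 °C
Reagents that add atoms: trimethylsilyldiazomethane, C[Si](C)(C)C=[N+]=[N-]
Why: Neutral esterification avoids epimerisation at C19, prevents the carboxylate from steering the next step, and provides the acyl donor for lactonisation.

**Step 16**
Reactants: 22 keto methyl ester; 7 (Z)-allylboronate
Product: 25 lactone triene, via allylborinic ester 23 (not isolated), via hydroxy ester 24 (not isolated)
Conditions: 7, n-BuLi, THF, −78 °C; TFAA; then 22, −78 °C → rt; aq. NaHCO3; CSA (cat.), CH2Cl2, rt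
Reagents that add atoms: none
Why: Ketone allylboration through an in situ borinic ester: in the Zimmerman–Traxler chair the γ-substituent of the (Z)-allyl unit is axial and the larger ketone substituent C19 equatorial, which puts the C6 chain cis to the lactone oxygen on the future ring A; Felkin–Anh approach anti to the quaternary C14 places C6 on the C18 face (concave face of the lactone), and the tertiary alcohol then closes the γ-lactone on the cis methyl ester.

**Step 17**
Reactants: 25 lactone triene
Product: 26 spirolactone with ring A closed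
Conditions: Grubbs second-generation catalyst (cat.), CH2Cl2 (2 mM), 40 °C
Reagents that add atoms: none
Why: Ring-closing metathesis between the C6 vinyl group and the 1,1-disubstituted acrylate alkene closes the six-membered ring A as a trisubstituted enoate with loss of ethylene; six-ring closure is far faster than eight- or ten-membered closures involving the distal alkene, and dilution suppresses cross-metathesis.

**Step 18**
Reactants: 26 spirolactone silyl ether
Product: 27 allylic alcohol
Conditions: HF·pyridine, THF, 0 °C → rt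
Reagents that add atoms: none
Why: Fluoride cleavage of the secondary allylic silyl ether; lactone and tert-butyl ester are stable.

**Step 19**
Reactants: 27 allylic alcohol
Product: 28 ring-C enone (cyclisation precursor)
Conditions: Dess–Martin periodinane, CH2Cl2, rt
Reagents that add atoms: none
Why: Dess–Martin oxidation of the allylic alcohol gives the C15 enone under non-basic conditions, so C19 and the alkene positions are untouched.

**Step 20**
Reactants: 28 ring-C enone
Product: 29 macrocyclic keto lactone
Conditions: Fe(acac)3 (30 mol %), PhSiH3, EtOH/(CH2OH)2, 60 °C, 2 mM, slow addition of 28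
Reagents that add atoms: none
Why: Proposed new method: an iron(III) hydride formed from Fe(acac)3, PhSiH3 and EtOH transfers H• to the terminal CH2 of the monosubstituted alkene (Markovnikov), creating the C20 methyl group and a nucleophilic secondary radical at C20 that adds to the enone β-carbon C17; the α-keto radical at C16 is reduced by Fe(II) to the enolate and protonated by the alcohol. The closest known reaction types are the iron-hydride reductive alkene–enone (Giese) coupling, known for intermolecular cases and common rings, and tin-hydride radical macrocyclisation onto enones; joining them for an 11-membered ring is the untested part. The ring closes 11-exo-trig (C20–C21–C2–C3–C4–C5–C6–C11–C19–C18–C17), with C16 outside the new ring. C17 is fixed by the tether: the chain hangs from C6 on the concave face of the cis-fused lactone, so the radical can reach C17 only on the face cis to C11 (cis-1,3 bridge across ring C); C20 is set in the macrocyclic transition state, where its methyl group is expected to point outward, 1,3-syn to the C2 methyl group. The step needs H• transfer to the unhindered terminal alkene and addition to C17, not C7: the ring-A alkene is an α,β-disubstituted, electron-poor ester alkene (slow H• acceptor, poor radical acceptor, and its attack would require an eight-membered ring), and high dilution suppresses intermolecular coupling.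

**Step 21**
Reactants: 29 macrocyclic keto lactone
Product: 30 1,2-dione tert-butyl ester
Conditions: SeO2, 1,4-dioxane, 90 °C
Reagents that add atoms: selenium dioxide, O=[Se]=O
Why: Riley oxidation: SeO2 attacks the enol of the only enolisable α-position (C16; C14 is quaternary), as in the camphor → camphorquinone case; the electron-poor ring-A alkene resists allylic oxidation and C17 is held by the bridge.

**Step 22**
Reactants: 30 1,2-dione tert-butyl ester
Product: 31 target acid (CNP0115928.1)
Conditions: TFA, CH2Cl2, 0 °C → rt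
Reagents that add atoms: none
Why: Acidolysis of the tert-butyl ester with loss of isobutene; the tertiary γ-lactone, the dione and the alkene should be stable to TFA.

**Compound list**
1 | (R)-citronellal, (3R)-3,7-dimethyloct-6-enal | C[C@H](CCC=C(C)C)CC=O | starting material
2 | (4R)-4,8-dimethylnona-1,7-diene | C[C@H](CCC=C(C)C)CC=C | intermediate
3 | 2,2-dimethyl-3-[(3R)-3-methylhex-5-en-1-yl]oxirane (epoxide epimers) | C[C@H](CCC1OC1(C)C)CC=C | intermediate (not isolated)
4 | (4R)-4-methylhept-6-enal | C[C@H](CCC=O)CC=C | intermediate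
5 | (2E,6R)-6-methylnona-2,8-dienal | C[C@H](CC/C=C/C=O)CC=C | intermediate
6 | (3E,7R)-7-methyldeca-1,3,9-triene | C[C@H](CC/C=C/C=C)CC=C | intermediate
7 | 2-[(2Z,7R)-7-methyldeca-2,9-dien-1-yl]-4,4,5,5-tetramethyl-1,3,2-dioxaborolane | C[C@H](CCC/C=C\CB1OC(C)(C)C(C)(C)O1)CC=C | intermediate
8 | methyl (S)-3-hydroxy-2-methylpropanoate (Roche ester) | COC(=O)[C@@H](C)CO | starting material
9 | methyl (S)-3-(tert-butyldimethylsilyloxy)-2-methylpropanoate | COC(=O)[C@@H](C)CO[Si](C)(C)C(C)(C)C | intermediate
10 | (S)-3-(tert-butyldimethylsilyloxy)-N-methoxy-N,2-dimethylpropanamide | CON(C)C(=O)[C@@H](C)CO[Si](C)(C)C(C)(C)C | intermediate (not isolated)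
11 | (S)-4-(tert-butyldimethylsilyloxy)-3-methylbutan-2-one | CC(=O)[C@@H](C)CO[Si](C)(C)C(C)(C)C | intermediate
12 | (S)-4-(tert-butyldimethylsilyloxy)-3-methylbut-1-en-2-yl trifluoromethanesulfonate | C=C(OS(=O)(=O)C(F)(F)F)[C@@H](C)CO[Si](C)(C)C(C)(C)C | intermediate
13 | tert-butyl (R)-4-(tert-butyldimethylsilyloxy)-3-methyl-2-methylidenebutanoate | C=C(C(=O)OC(C)(C)C)[C@@H](C)CO[Si](C)(C)C(C)(C)C | intermediate
14 | tert-butyl (R)-4-hydroxy-3-methyl-2-methylidenebutanoate | C=C(C(=O)OC(C)(C)C)[C@@H](C)CO | intermediate
15 | tert-butyl (R)-4-iodo-3-methyl-2-methylidenebutanoate | C=C(C(=O)OC(C)(C)C)[C@@H](C)CI | intermediate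
16 | (E)-crotonaldehyde | C/C=C/C=O | starting material
17 | (E)-1-(tert-butyldimethylsilyloxy)buta-1,3-diene | C=C/C=C/O[Si](C)(C)C(C)(C)C | intermediate
18 | citraconic anhydride | CC1=CC(=O)OC1=O | starting material
19 | rac-(3aR,4S,7aR)-4-(tert-butyldimethylsilyloxy)-3a-methyl-3a,4,7,7a-tetrahydro-2-benzofuran-1,3-dione (racemate; the enantiomer carried on is shown) | C[C@@]12C(=O)OC(=O)[C@@H]1CC=C[C@@H]2O[Si](C)(C)C(C)(C)C | intermediate
20 | [(2R)-3-(tert-butoxycarbonyl)-2-methylbut-3-en-1-yl]zinc iodide | C=C(C(=O)OC(C)(C)C)[C@@H](C)C[Zn]I | intermediate (not isolated)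
21 | (1R,2S,6R)-6-[(3S)-5-tert-butoxy-3-methyl-4-methylidene-5-oxopentanoyl]-2-(tert-butyldimethylsilyloxy)-1-methylcyclohex-3-ene-1-carboxylic acid | OC(=O)[C@@]1(C)[C@@H](O[Si](C)(C)C(C)(C)C)C=CC[C@H]1C(=O)C[C@H](C)C(=C)C(=O)OC(C)(C)C | intermediate
22 | methyl ester of 21 | COC(=O)[C@@]1(C)[C@@H](O[Si](C)(C)C(C)(C)C)C=CC[C@H]1C(=O)C[C@H](C)C(=C)C(=O)OC(C)(C)C | intermediate
23 | butyl[(2Z,7R)-7-methyldeca-2,9-dien-1-yl]borinic acid 2,3-dimethyl-3-(trifluoroacetoxy)butan-2-yl ester | C[C@H](CCC/C=C\CB(CCCC)OC(C)(C)C(C)(C)OC(=O)C(F)(F)F)CC=C | intermediate (not isolated)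
24 | hydroxy ester: 22 with the C11 ketone converted into the tertiary carbinol (C11 R) bearing the (3S,7R)-7-methyldeca-1,9-dien-3-yl group (C6 S) | C=C[C@H](CCC[C@@H](C)CC=C)[C@](O)(C[C@H](C)C(=C)C(=O)OC(C)(C)C)[C@@H]1CC=C[C@H](O[Si](C)(C)C(C)(C)C)[C@]1(C)C(=O)OC | intermediate (not isolated)
25 | (3R,3aR,7S,7aR)-3-[(2S)-3-(tert-butoxycarbonyl)-2-methylbut-3-en-1-yl]-7-(tert-butyldimethylsilyloxy)-7a-methyl-3-[(3S,7R)-7-methyldeca-1,9-dien-3-yl]-3a,4,7,7a-tetrahydro-2-benzofuran-1(3H)-one | C=C[C@H](CCC[C@@H](C)CC=C)[C@@]1(C[C@H](C)C(=C)C(=O)OC(C)(C)C)OC(=O)[C@@]2(C)[C@@H](O[Si](C)(C)C(C)(C)C)C=CC[C@@H]12 | intermediate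
26 | spirolactone: ring A (tert-butyl cyclohex-1-ene-1-carboxylate, C7=C8) spiro at C11 to the cis-fused γ-lactone/ring C; C15–OTBS, C16=C17; (4R)-4-methylhept-6-en-1-yl chain at C6; C2 R, C6 S, C9 S, C11 R, C14 R, C15 S, C19 R | C=CC[C@H](C)CCC[C@H]1C=C(C(=O)OC(C)(C)C)[C@@H](C)C[C@@]12OC(=O)[C@@]1(C)[C@@H](O[Si](C)(C)C(C)(C)C)C=CC[C@H]12 | intermediate
27 | allylic alcohol: 26 with free C15–OH (C15 S) | C=CC[C@H](C)CCC[C@H]1C=C(C(=O)OC(C)(C)C)[C@@H](C)C[C@@]12OC(=O)[C@@]1(C)[C@@H](O)C=CC[C@H]12 | intermediate
28 | spirolactone enone: 27 oxidised to the C15 ketone conjugated with C16=C17; terminal alkene chain at C6 | C=CC[C@H](C)CCC[C@H]1C=C(C(=O)OC(C)(C)C)[C@@H](C)C[C@@]12OC(=O)[C@@]1(C)C(=O)C=CC[C@H]12 | intermediate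
29 | macrocyclic keto lactone: 11-membered ring closed by the C17–C20 bond, C15 ketone, C16 CH2, tert-butyl ester; C2 R, C6 S, C9 S, C11 R, C14 R, C17 S (CIP priority change only), C19 R, C20 R | C[C@@H]1CCC[C@H]2C=C(C(=O)OC(C)(C)C)[C@@H](C)C[C@@]23OC(=O)[C@@]2(C)C(=O)C[C@H](C[C@H]23)[C@H](C)C1 | intermediate
30 | tert-butyl ester of the target (C15/C16 1,2-dione) | C[C@@H]1CCC[C@H]2C=C(C(=O)OC(C)(C)C)[C@@H](C)C[C@@]23OC(=O)[C@@]2(C)C(=O)C(=O)[C@H](C[C@H]23)[C@H](C)C1 | intermediate
31 | CNP0115928.1 (C2 R, C6 S, C9 S, C11 R, C14 R, C17 R, C19 R, C20 R) | C[C@@H]1CCC[C@H]2C=C(C(=O)O)[C@@H](C)C[C@@]23OC(=O)[C@@]2(C)C(=O)C(=O)[C@H](C[C@H]23)[C@H](C)C1 | target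

**Step count and risks**
Total: 22 steps. Longest linear sequence: 15 steps (8 → 31; steps 6–11 and 14–22).

Step 20 (macrocyclisation). The hydride may reduce the enone or the ring-A alkene, or the C20 radical may be quenched before the slow 11-membered closure; the C20 configuration may also come out mixed. The fallback generates the same radical by iodine abstraction, which is known tin-hydride radical macrocyclisation chemistry. It sets out from 26: oxymercuration–demercuration (Hg(OAc)2, THF/H2O; NaBH4) of the terminal alkene should give the secondary alcohol F1; I2/PPh3/imidazole the secondary iodide F2; HF·pyridine the iodo allylic alcohol F3; Dess–Martin oxidation the iodo enone F4. Slow addition of Bu3SnH/AIBN to F4 in refluxing benzene at high dilution should close the ring and return to the route at 29.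

Step 16 (allylboration). Facial selectivity at the ketone may be poor, because the axial γ-substituent of the (Z)-allyl unit is pressed against C18 in the Felkin-type chair, so the C11 epimer may compete. The fallback replaces substrate control by catalyst control. It sets out from 7: KHF2 gives the potassium trifluoroborate F5, and TMSCl/i-PrOH converts it into the diisopropyl boronate F6. Allylboration of 22 with F6 under catalysis by a chiral 3,3′-dibromo-BINOL (the enantiomer that reinforces the wanted face, the (Z)-geometry still fixing C6 relative to C11) gives 24, and acid lactonisation comes back to the route at 25.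

Step 21 (α-oxidation). Hot SeO2 may over-oxidise the product or enolise the new dione toward C17 (diosphenol formation, dehydrogenation). The fallback is a two-stage oxidation in the cold. It sets out from 29: KHMDS then Davis oxaziridine (THF, −78 °C) gives the α-hydroxy ketone F7, and Dess–Martin oxidation returns to the route at 30.

**Further compounds**
F1 | step 20 | secondary alcohol (Markovnikov hydrate of the terminal alkene of 26, carbinol epimers) | CC(O)C[C@H](C)CCC[C@H]1C=C(C(=O)OC(C)(C)C)[C@@H](C)C[C@@]12OC(=O)[C@@]1(C)[C@@H](O[Si](C)(C)C(C)(C)C)C=CC[C@H]12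
F2 | step 20 | secondary iodide | CC(I)C[C@H](C)CCC[C@H]1C=C(C(=O)OC(C)(C)C)[C@@H](C)C[C@@]12OC(=O)[C@@]1(C)[C@@H](O[Si](C)(C)C(C)(C)C)C=CC[C@H]12
F3 | step 20 | iodo allylic alcohol | CC(I)C[C@H](C)CCC[C@H]1C=C(C(=O)OC(C)(C)C)[C@@H](C)C[C@@]12OC(=O)[C@@]1(C)[C@@H](O)C=CC[C@H]12
F4 | step 20 | iodo enone | CC(I)C[C@H](C)CCC[C@H]1C=C(C(=O)OC(C)(C)C)[C@@H](C)C[C@@]12OC(=O)[C@@]1(C)C(=O)C=CC[C@H]12
F5 | step 16 | potassium [(2Z,7R)-7-methyldeca-2,9-dien-1-yl]trifluoroborate | [K+].F[B-](F)(F)C/C=C\CCC[C@@H](C)CC=C
F6 | step 16 | diisopropyl [(2Z,7R)-7-methyldeca-2,9-dien-1-yl]boronate | CC(C)OB(C/C=C\CCC[C@@H](C)CC=C)OC(C)C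
F7 | step 21 | α-hydroxy ketone (C16–OH, carbinol epimers) | C[C@@H]1CCC[C@H]2C=C(C(=O)OC(C)(C)C)[C@@H](C)C[C@@]23OC(=O)[C@@]2(C)C(=O)C(O)[C@H](C[C@H]23)[C@H](C)C1
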